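## Retrosynthetic overview

1. C7–C8 (key bond): 3,4,5-trimethoxybenzaldehyde 1 and acetaldehyde 2 are joined through the cofactor-bound acyl anion equivalent 3 (Breslow enaminol of 1) to give (R)-α-hydroxy ketone 4; C8 is set here.
2. C8–O(aryl): Mitsunobu coupling of 4 with 4-allyl-2,6-dimethoxyphenol 5, through alkoxyphosphonium ion 6, gives (S)-α-aryloxy ketone 7 with inversion.
3. C7–H: chelation-controlled hydride reduction of 7 gives the target 8 (erythro, 7R,8S).
4. Rings: none is formed; ring A (trimethoxyphenyl) arrives with 1 and ring B (allyl-dimethoxyphenyl) with 5, in that order.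

Assumption: C7 is the carbinol carbon, C8 the ether-bearing carbon and C9 the methyl, so the target is (7R,8S) = (1R,2S), erythro; recombinant benzaldehyde lyase is taken as an obtainable catalyst, not a starting material.

## Route

Step 1
Reactants: 1 3,4,5-trimethoxybenzaldehyde; 2 acetaldehyde
Product: 4 (R)-2-hydroxy-1-(3,4,5-trimethoxyphenyl)propan-1-one, via cofactor-bound Breslow enaminol 3 (not isolated)
Conditions: benzaldehyde lyase from Pseudomonas fluorescens (recombinant, about 20 U/mL), thiamine diphosphate (0.15 mM), MgSO4 (2.5 mM), 2 (5 equiv, fed in portions), 50 mM KH2PO4/K2HPO4 buffer pH 8.0–DMSO 4:1, 30 °C, 24–48 h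
Reagents that add atoms: none
Why: Thiamine-diphosphate-dependent enzymatic cross-acyloin (benzoin-type) carboligation, in which the cofactor ylide adds to the formyl carbon of 1 and tautomerises to the nucleophilic enaminol 3, an acyl anion equivalent that attacks the carbonyl carbon of 2, so that two naturally electrophilic carbonyl carbons are joined as C7–C8, while the active site (which takes electron-rich methoxybenzaldehydes as donors and acetaldehyde as acceptor) delivers 3 to one face of 2 and sets C8 as (R) in high ee in a pure addition with no co-product.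

Step 2
Reactants: 4 (R)-2-hydroxy-1-(3,4,5-trimethoxyphenyl)propan-1-one; 5 4-allyl-2,6-dimethoxyphenol
Product: 7 (S)-2-(4-allyl-2,6-dimethoxyphenoxy)-1-(3,4,5-trimethoxyphenyl)propan-1-one, via alkoxyphosphonium ion 6 (not isolated)
Conditions: 5 (1.3 equiv), PPh3 (1.5 equiv), DIAD (1.5 equiv, added last, dropwise), THF, 0 °C → rt, 12 h
Reagents that add atoms: none
Why: Mitsunobu etherification, in which the alcohol of 4 is activated as alkoxyphosphonium ion 6 and the phenoxide of 5 (pKa about 10) displaces triphenylphosphine oxide by SN2 at a carbon activated by the adjacent carbonyl group, inverting C8 from (R) to (S) under neutral, cold conditions that should not enolise the ketone, while the allyl group and the methyl ethers are spectators.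

Step 3
Reactants: 7 (S)-2-(4-allyl-2,6-dimethoxyphenoxy)-1-(3,4,5-trimethoxyphenyl)propan-1-one
Product: 8 (1R,2S)-2-(4-allyl-2,6-dimethoxyphenoxy)-1-(3,4,5-trimethoxyphenyl)propan-1-ol
Conditions: Zn(BH4)2 (0.6 equiv, titrated 0.15 M stock solution in Et2O), Et2O–CH2Cl2 1:1, −40 → −20 °C, 2 h; then 1 M aq HCl, 0 °C; chromatography to remove the minor threo isomer
Reagents that add atoms: none
Why: Chelation-controlled (Cram-chelate) hydride reduction, in which divalent zinc ties the ketone oxygen and the C8 aryl ether oxygen into a five-membered chelate in a weakly coordinating solvent and hydride enters from the face of the small C8–H, anti to the C8 methyl group, giving the 1,2-anti (erythro) alcohol and so setting C7 as (R) from C8 (S), while the isolated alkene is not hydroborated at this temperature.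

## Compound list

1 | 3,4,5-trimethoxybenzaldehyde | COc1cc(C=O)cc(OC)c1OC | starting material
2 | acetaldehyde | CC=O | starting material
3 | cofactor-bound Breslow enaminol: thiamine diphosphate carrying C(OH)(3,4,5-trimethoxyphenyl)= on thiazole C2 (acyl anion equivalent of 1) | Cc1ncc(CN2C(C)=C(CCOP(=O)(O)OP(=O)(O)O)SC2=C(O)c3cc(OC)c(OC)c(OC)c3)c(N)n1 | intermediate
4 | (R)-2-hydroxy-1-(3,4,5-trimethoxyphenyl)propan-1-one | C[C@@H](O)C(=O)c1cc(OC)c(OC)c(OC)c1 | intermediate
5 | 4-allyl-2,6-dimethoxyphenol (methoxyeugenol) | C=CCc1cc(OC)c(O)c(OC)c1 | starting material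
6 | {[(R)-1-oxo-1-(3,4,5-trimethoxyphenyl)propan-2-yl]oxy}triphenylphosphonium ion | C[C@@H](O[P+](c1ccccc1)(c1ccccc1)c1ccccc1)C(=O)c1cc(OC)c(OC)c(OC)c1 | intermediate
7 | (S)-2-(4-allyl-2,6-dimethoxyphenoxy)-1-(3,4,5-trimethoxyphenyl)propan-1-one | C=CCc1cc(OC)c(O[C@@H](C)C(=O)c2cc(OC)c(OC)c(OC)c2)c(OC)c1 | intermediate
8 | (1R,2S)-2-(4-allyl-2,6-dimethoxyphenoxy)-1-(3,4,5-trimethoxyphenyl)propan-1-ol (erythro; 7R,8S) | C=CCc1cc(OC)c(O[C@@H](C)[C@H](O)c2cc(OC)c(OC)c(OC)c2)c(OC)c1 | target

## Step count and risks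

Total step count: 3.
Longest linear sequence: 3 steps (1 → 4 → 7 → 8; 2 and 5 are bought).

The three steps most likely to fail, most risky first:

Step 2 (Mitsunobu on an α-hydroxy aryl ketone with a di-ortho-substituted phenol). The risks are elimination of the activated alcohol to the aryl vinyl ketone, partial racemisation at the enolisable C8, and slow attack by the hindered phenoxide. The fallback sets out from 4 and comes back at 7. The alcohol is first turned into an isolated sulfonate with Tf2O and 2,6-lutidine in CH2Cl2 at −78 °C, giving (R)-1-oxo-1-(3,4,5-trimethoxyphenyl)propan-2-yl trifluoromethanesulfonate F4 with retention. F4 is then displaced by the phenoxide of 5 (5, Cs2CO3, MeCN, −20 → 0 °C) in a separate SN2 step with inversion to give 7.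

Step 3 (chelation-controlled reduction). The risk is that the weakly basic, hindered aryl ether oxygen chelates poorly and the erythro:threo ratio is low. The fallback sets out from 7 and comes back at 8. The ketone is reduced on purpose under non-chelating Felkin–Anh control with LiBH(s-Bu)3 in THF at −78 °C to the threo alcohol (1S,2S)-2-(4-allyl-2,6-dimethoxyphenoxy)-1-(3,4,5-trimethoxyphenyl)propan-1-ol F5. C7 is then inverted by a Mitsunobu reaction with 4-nitrobenzoic acid (PPh3, DIAD, THF, 0 °C) to give (1R,2S)-2-(4-allyl-2,6-dimethoxyphenoxy)-1-(3,4,5-trimethoxyphenyl)propyl 4-nitrobenzoate F6. Methanolysis (K2CO3, MeOH, rt) gives 8.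

Step 1 (enzymatic cross-acyloin). The risks are low activity or poor solubility of 1 and competing self-benzoin formation. The fallback sets out from 1 and comes back at 4, and still makes the C7–C8 bond with an acyl anion, now a stoichiometric one, with stereocontrol moved to a catalytic reduction.
- Aldehyde 1 is condensed with propane-1,3-dithiol (BF3·OEt2 cat., CH2Cl2, 0 °C → rt) to give 2-(3,4,5-trimethoxyphenyl)-1,3-dithiane F1.
- F1 is lithiated (n-BuLi, THF, −78 °C) and acylated with N-methoxy-N-methylacetamide to give 1-[2-(3,4,5-trimethoxyphenyl)-1,3-dithian-2-yl]ethan-1-one F2.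
- Corey–Bakshi–Shibata reduction (BH3·SMe2, 10 mol% (S)-1-methyl-3,3-diphenyltetrahydro-1H,3H-pyrrolo[1,2-c][1,3,2]oxazaborole, THF, −20 °C), with the dithianyl carbon as the large group, gives (R)-1-[2-(3,4,5-trimethoxyphenyl)-1,3-dithian-2-yl]ethan-1-ol F3.
- Dithiane removal (MeI, CaCO3, MeCN–H2O 9:1, 40 °C) gives 4.

Further compounds
F1 | step 1 | 2-(3,4,5-trimethoxyphenyl)-1,3-dithiane | COc1cc(cc(OC)c1OC)C1SCCCS1
F2 | step 1 | 1-[2-(3,4,5-trimethoxyphenyl)-1,3-dithian-2-yl]ethan-1-one | CC(=O)C1(SCCCS1)c2cc(OC)c(OC)c(OC)c2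
F3 | step 1 | (R)-1-[2-(3,4,5-trimethoxyphenyl)-1,3-dithian-2-yl]ethan-1-ol | C[C@@H](O)C1(SCCCS1)c2cc(OC)c(OC)c(OC)c2
F4 | step 2 | (R)-1-oxo-1-(3,4,5-trimethoxyphenyl)propan-2-yl trifluoromethanesulfonate | C[C@@H](OS(=O)(=O)C(F)(F)F)C(=O)c1cc(OC)c(OC)c(OC)c1
F5 | step 3 | (1S,2S)-2-(4-allyl-2,6-dimethoxyphenoxy)-1-(3,4,5-trimethoxyphenyl)propan-1-ol | C=CCc1cc(OC)c(O[C@@H](C)[C@@H](O)c2cc(OC)c(OC)c(OC)c2)c(OC)c1
F6 | step 3 | (1R,2S)-2-(4-allyl-2,6-dimethoxyphenoxy)-1-(3,4,5-trimethoxyphenyl)propyl 4-nitrobenzoate | C=CCc1cc(OC)c(O[C@@H](C)[C@H](OC(=O)c2ccc(cc2)[N+](=O)[O-])c3cc(OC)c(OC)c(OC)c3)c(OC)c1
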